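Remark on the chemistry: the counter-ions of the Vilsmeier reagent and of iminium salt 5 are written as chloride, and N-acetyl-L-isoleucine (Ac-Ile-OH) is taken as a representative mono-N-protected amino acid ligand for the C–H alkylation.

## Analysis of the target

The target (C29H40O7) is a depside in which two benzoic acid units are joined through an aryl ester, with no further ring and no stereocentre, so the problem is one of regiochemistry and chemoselectivity only. Ring A is a 2-heptyl-4,6-dimethoxybenzoyl group; ring B, numbered from the carbon that bears CO2H, carries methoxy at C2, the ring A acyloxy group at C4 and a pentyl chain at C6. The aryl ester is a phenol ester and open to hydrolysis and transacylation, although its carbonyl is shielded by the two ortho substituents of ring A. The free carboxylic acid of ring B sits between two ortho substituents and can lose CO2 under acid, on heating or in the presence of Ag2CO3, and the electron-rich C3 and C5 positions of ring A react readily with electrophiles. The difficulties are the esterification of a di-ortho-substituted benzoic acid, keeping one carboxyl free while the other is esterified, and the 1,2,3,5-substitution pattern of both rings. The strategy rests on ring B: C2 is blocked by methoxy, so in the pentyl-free acid C6 holds the only C–H bond ortho to the C1 carboxyl group. The acid itself can therefore steer a metal to exactly the carbon that must receive the pentyl chain.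

## Retrosynthetic reasoning

C6–pentyl bond of ring B. The target, 4-[(2-heptyl-4,6-dimethoxybenzoyl)oxy]-2-methoxy-6-pentylbenzoic acid 14, is cut between C6 of ring B and the first carbon of the pentyl chain. This gives the pentyl-free depside acid 12 and potassium pentyltrifluoroborate 13. The cut is made here because it is the only C–C bond whose formation can be directed by a group the target already contains, the free carboxyl. It also removes the one substituent that keeps ring B from being a purchasable benzoic acid. The forward reaction has to functionalise a single C–H bond in the presence of the depside ester and of electron-rich ring A, without a protecting group on the acid.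

Free acid of 12. The carboxyl group of 12 is traced back to the benzyl ester 11. A mask is needed because the ring B carboxyl must stay silent while the depside ester is made. Benzyl is chosen because it leaves by neutral hydrogenolysis, which cannot touch the aryl ester.

Depside ester bond. Ester 11 is cut at the acyl C–O bond into 2-heptyl-4,6-dimethoxybenzoyl chloride 8 and benzyl 4-hydroxy-2-methoxybenzoate 10. The hindered ring A acid is activated as strongly as possible, and phenol 10 offers only one nucleophilic site, so no selectivity question arises.

Benzyl ester of 10. Phenol 10 comes from purchased 4-hydroxy-2-methoxybenzoic acid 9 by alkylation at the carboxylate oxygen. Ring B then needs no ring chemistry at all before the key step.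

Carboxyl carbon of ring A. Acid chloride 8 goes back to acid 7 and then to aldehyde 6, whose formyl C–aryl bond is cut to give 1-heptyl-3,5-dimethoxybenzene 4. The cut is placed here because electrophilic substitution of 4 favours the carbon para to one methoxy group and next to the heptyl chain, which is the position required. A directed metalation would instead go between the two methoxy groups, so an electrophilic formylation followed by oxidation is used.

Aryl–heptyl bond. Arene 4 is cut between the ring and the chain into 1-bromo-3,5-dimethoxybenzene 1 and 1-bromoheptane 2, the latter used as its Grignard reagent 3. A cross-coupling places the chain at the carbon that already holds bromine, so its position is fixed by the starting material.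

## Alternatives that were turned down

Alternative 1: Ring A is disconnected at its C1–C2 bond, back to the acyclic ring B aryl ester A2, benzyl 2-methoxy-6-pentyl-4-[(3,5,7-trioxotetradecanoyl)oxy]benzoate. In the forward step a mild amine base would trigger aldol attack of C2 on the C7 ketone and dehydration, giving the dihydroxy depside ester A1.

- For it: the substitution pattern of ring A follows from the chain, so no regioisomer can arise there, and the hindered esterification is avoided because the ester exists before ring A does. On these two points it is stronger than the chosen route.
- Against it: A2 is an activated aryl ester of a polyketo acid. The C5 enol oxygen or C6 can attack the ester carbonyl and expel the ring B phenoxide, which destroys the depside bond the route is meant to keep. A2 would also have to be built by iterated acylations on a ring B that already carries its pentyl chain. A1 then needs two O-methylations, one of them on a chelated phenol, and a debenzylation.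
- Comparison: the chosen strategy has a short sequence of stable aromatic intermediates and no steps after the key step.

Alternative 2: The depside is cut at the O–C4 bond of ring B. Acid 7 would be coupled with the ring B arylboronic acid A4 in a Chan–Lam O-arylation mediated by Cu(OTf)2, giving the tert-butyl ester A3 of the target.

- For it: the new bond is made at the phenolic carbon, so the shielding of the ring A carbonyl does not matter. The union is fully convergent, and the finished acid is never exposed to silver. On these points it is as strong as or stronger than the chosen route.
- Against it: A4 must carry pentyl, methoxy, ester and boron in a 1,2,3,5-pattern. The hard part of ring B is therefore only moved into a multi-step fragment synthesis. O-Arylation of carboxylic acids of this kind usually needs stoichiometric Cu(OTf)2 and excess boronic acid, with protodeboronation and oxidative hydroxylation competing. A3 still requires acidolysis next to an acid that is prone to decarboxylation.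
- Comparison: the chosen strategy takes ring B from a purchased acid and installs the chain in one operation.

Alternative 3: Ring B is disconnected at C1–C2 and C5–C6. The diene A6, a ketene acetal carrying the ring A aroyloxy group on its central carbon, would add to benzyl oct-2-ynoate A7 in a Diels–Alder reaction. Loss of one acetal methoxy group as its alcohol would aromatise the adduct to the benzyl ester A5 of the target.

- For it: all four substituents of ring B are set in one ring-forming step, with the regiochemistry dictated by the polarisation of diene and ynoate. No precious late intermediate is subjected to C–H activation. On these points it is stronger than the chosen route.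
- Against it: A6 is both a ketene acetal and an enol ester, so it is hydrolytically and thermally fragile. Making it requires O-acylation of an enolate by the hindered ring A acyl donor, the same steric problem in a worse setting with C-acylation competing. A7 is a β-alkyl ynoate of modest reactivity, so heating is needed. A5 still has to be debenzylated.
- Comparison: the chosen strategy handles only robust compounds before its single risky step.

Key step: step 8

## Route

Step 1
Reactants: 1 1-bromo-3,5-dimethoxybenzene; 2 1-bromoheptane
Product: 4 1-heptyl-3,5-dimethoxybenzene, via heptylmagnesium bromide 3 (not isolated)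
Conditions: 2, Mg, THF, 40 °C; then 1, NiCl2(dppp) (2 mol%), THF, 0 °C to reflux
Reagents that add atoms: none
Why: Kumada coupling; the primary alkyl Grignard reagent 3 transmetalates to the aryl–nickel species formed from 1, the bidentate phosphine dppp favours reductive elimination over β-hydride elimination, and the methoxy groups are inert to the Grignard reagent.

Step 2
Reactants: 4 1-heptyl-3,5-dimethoxybenzene
Product: 6 2-heptyl-4,6-dimethoxybenzaldehyde, via aryl dimethyliminium chloride 5 (not isolated)
Conditions: POCl3, DMF, 0 °C to 70 °C; then aq NaOAc, rt
Reagents that add atoms: N,N-dimethylformamide, CN(C)C=O; water, O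
Why: Vilsmeier–Haack formylation; the chloroiminium electrophile made from DMF and POCl3 should attack C2 of 4, para to one methoxy group and ortho to the other, rather than C4, which is flanked by both methoxy groups; C2 and C6 are equivalent by symmetry, DMF supplies the formyl carbon, and aqueous acetate hydrolyses iminium salt 5 to the aldehyde, whose carbonyl oxygen comes from water.

Step 3
Reactants: 6 2-heptyl-4,6-dimethoxybenzaldehyde
Product: 7 2-heptyl-4,6-dimethoxybenzoic acid
Conditions: NaClO2, NaH2PO4, 2-methyl-2-butene (excess), t-BuOH/H2O, 0 °C to rt
Reagents that add atoms: sodium chlorite, [Na+].[O-]Cl=O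
Why: Pinnick oxidation; chlorous acid adds to the aldehyde and fragments to the acid, and the alkene in excess traps the hypochlorous acid by-product, which would otherwise chlorinate C3 or C5 of the electron-rich ring.

Step 4
Reactants: 7 2-heptyl-4,6-dimethoxybenzoic acid
Product: 8 2-heptyl-4,6-dimethoxybenzoyl chloride
Conditions: (COCl)2, DMF (cat.), CH2Cl2, 0 °C to rt; concentrated and used crude
Reagents that add atoms: oxalyl chloride, ClC(=O)C(=O)Cl
Why: Acid chloride formation through the chloroiminium catalyst generated from DMF; the conditions are mild enough to leave the aryl methyl ethers intact, and all by-products are gases.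

Step 5
Reactants: 9 4-hydroxy-2-methoxybenzoic acid
Product: 10 benzyl 4-hydroxy-2-methoxybenzoate
Conditions: BnBr (1.05 equiv), KHCO3, DMF, rt to 40 °C
Reagents that add atoms: benzyl bromide, BrCc1ccccc1
Why: Chemoselective SN2 alkylation of the carboxylate; hydrogen carbonate deprotonates the carboxylic acid but not the phenol, so only the carboxyl oxygen is benzylated and the C4 hydroxyl stays free.

Step 6
Reactants: 8 2-heptyl-4,6-dimethoxybenzoyl chloride; 10 benzyl 4-hydroxy-2-methoxybenzoate
Product: 11 benzyl 4-[(2-heptyl-4,6-dimethoxybenzoyl)oxy]-2-methoxybenzoate
Conditions: Et3N, DMAP (0.2 equiv), CH2Cl2, 0 °C to reflux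
Reagents that add atoms: none
Why: Nucleophilic acyl substitution with DMAP catalysis; the phenol of 10 is the only nucleophile and is acidic enough (para ester) to be largely ionised by Et3N, while the electron-rich chloride 8 reacts with considerable acylium character, which offsets the shielding by its two ortho substituents.

Step 7
Reactants: 11 benzyl 4-[(2-heptyl-4,6-dimethoxybenzoyl)oxy]-2-methoxybenzoate
Product: 12 4-[(2-heptyl-4,6-dimethoxybenzoyl)oxy]-2-methoxybenzoic acid
Conditions: H2 (1 atm), Pd/C (10%), EtOAc, rt
Reagents that add atoms: none
Why: Hydrogenolysis of the benzylic C–O bond under neutral conditions; the aryl ester, the methyl ethers and both arenes are inert at room temperature and atmospheric pressure.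

Step 8
Reactants: 12 4-[(2-heptyl-4,6-dimethoxybenzoyl)oxy]-2-methoxybenzoic acid; 13 potassium pentyltrifluoroborate
Product: 14 4-[(2-heptyl-4,6-dimethoxybenzoyl)oxy]-2-methoxy-6-pentylbenzoic acid (target)
Conditions: Pd(OAc)2 (10 mol%), Ac-Ile-OH (20 mol%), Ag2CO3 (2 equiv), 1,4-benzoquinone (20 mol%), 13 (3 equiv), t-BuOH, 90 °C; then aq HCl
Reagents that add atoms: none
Why: Carboxylate-directed ortho C–H alkylation: the carboxylate of 12, formed with Ag2CO3, binds divalent palladium, and concerted metalation–deprotonation of the C6–H bond, assisted by the carboxylate and amidate of the amino acid ligand, should give a five-membered aryl palladacycle. Transmetalation of the pentyl group from 13 (after slow release of the boron species in the protic medium) and benzoquinone-promoted C(sp2)–C(sp3) reductive elimination then form the C6–pentyl bond, and Ag2CO3 reoxidises zerovalent palladium to divalent palladium. The closest known reaction type is the ortho C–H alkylation of free benzoic acids with alkylboronic acids or alkyltrifluoroborates under divalent palladium with Ag2CO3 as oxidant and a mono-N-protected amino acid ligand. No ring is closed and no stereocentre is formed. The step needs site selectivity, and the substrate supplies it: C2 is blocked by methoxy, so C6 holds the only C–H bond ortho to the directing carboxylate and a second alkylation is impossible. The ester carbonyl of ring A cannot serve as a competing directing group for its own ring, because both of its ortho positions carry substituents (heptyl and methoxy). The depside ester should survive because its carbonyl is shielded on both sides and t-BuOH is a poor nucleophile, and the excess of 13 compensates for pentyl groups lost through β-hydride elimination and protodeboronation.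

## Compound list

1 | 1-bromo-3,5-dimethoxybenzene | COc1cc(Br)cc(OC)c1 | starting material
2 | 1-bromoheptane | CCCCCCCBr | starting material
3 | heptylmagnesium bromide | CCCCCCC[Mg]Br | intermediate
4 | 1-heptyl-3,5-dimethoxybenzene | CCCCCCCc1cc(OC)cc(OC)c1 | intermediate
5 | N-[(2-heptyl-4,6-dimethoxyphenyl)methylidene]-N-methylmethanaminium chloride | CCCCCCCc1cc(OC)cc(OC)c1C=[N+](C)C.[Cl-] | intermediate
6 | 2-heptyl-4,6-dimethoxybenzaldehyde | CCCCCCCc1cc(OC)cc(OC)c1C=O | intermediate
7 | 2-heptyl-4,6-dimethoxybenzoic acid | CCCCCCCc1cc(OC)cc(OC)c1C(=O)O | intermediate
8 | 2-heptyl-4,6-dimethoxybenzoyl chloride | CCCCCCCc1cc(OC)cc(OC)c1C(=O)Cl | intermediate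
9 | 4-hydroxy-2-methoxybenzoic acid | COc1cc(O)ccc1C(=O)O | starting material
10 | benzyl 4-hydroxy-2-methoxybenzoate | COc1cc(O)ccc1C(=O)OCc1ccccc1 | intermediate
11 | benzyl 4-[(2-heptyl-4,6-dimethoxybenzoyl)oxy]-2-methoxybenzoate | CCCCCCCc1cc(OC)cc(OC)c1C(=O)Oc1ccc(C(=O)OCc2ccccc2)c(OC)c1 | intermediate
12 | 4-[(2-heptyl-4,6-dimethoxybenzoyl)oxy]-2-methoxybenzoic acid | CCCCCCCc1cc(OC)cc(OC)c1C(=O)Oc1ccc(C(=O)O)c(OC)c1 | intermediate
13 | potassium pentyltrifluoroborate | CCCCC[B-](F)(F)F.[K+] | starting material
14 | 4-[(2-heptyl-4,6-dimethoxybenzoyl)oxy]-2-methoxy-6-pentylbenzoic acid | CCCCCCCc1cc(OC)cc(OC)c1C(=O)Oc1cc(CCCCC)c(C(=O)O)c(OC)c1 | target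

## Step count and least certain steps

Total step count: 8. Longest linear sequence: 7 steps (steps 1, 2, 3, 4, 6, 7 and 8); step 5 is the one-step ring B branch.

Key step, step 8. Three processes are most likely to go wrong.
- Protodecarboxylation: the ortho-methoxy carboxylate of 12, and even more the di-ortho-substituted carboxylate of 14, can lose CO2 under monovalent silver and divalent palladium at 90 °C.
- Loss of the pentyl group before C–C bond formation, through β-hydride elimination of the pentylpalladium intermediate or protodeboronation of 13, which would stall conversion.
- Undirected electrophilic palladation at C3 or C5 of electron-rich ring A, leading to oxidative side reactions.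

Fallback for step 8: it sets out from 8 and comes back to the route at 14, and the pentyl chain is brought in with ring B instead of being attached last. Purchased 2,4-dihydroxy-6-pentylbenzoic acid F1 would be benzylated at the carboxylate as in step 5 (BnBr, KHCO3, DMF) to give benzyl 2,4-dihydroxy-6-pentylbenzoate F2. Acylation of F2 with 8 (Et3N, DMAP, CH2Cl2) should occur at the free 4-hydroxyl, because the 2-hydroxyl is held in a hydrogen bond to the ester carbonyl, and would give benzyl 4-[(2-heptyl-4,6-dimethoxybenzoyl)oxy]-2-hydroxy-6-pentylbenzoate F3. Methylation of the remaining phenol (MeI, K2CO3, acetone, reflux) would give benzyl 4-[(2-heptyl-4,6-dimethoxybenzoyl)oxy]-2-methoxy-6-pentylbenzoate F4. Hydrogenolysis of F4 as in step 7 (H2, Pd/C, EtOAc) would deliver 14.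

Acylation, step 6. Acyl transfer at the di-ortho-substituted carbonyl of 8 may be slow. Hydrolysis of 8 back to 7 by adventitious water could then win, and prolonged heating with the amine base could lead to decomposition of the chloride.

Fallback for step 6: it sets out from 7 and 10 and comes back to the route at 11, so that step 4 is not needed. Acid 7 and phenol 10 would be stirred with trifluoroacetic anhydride in toluene at room temperature. Acid 7 is converted into 2-heptyl-4,6-dimethoxybenzoic trifluoroacetic anhydride F5, which ionises to a linear acylium species stabilised by the two methoxy groups. Attack on this species is not subject to the steric shielding, and capture by the phenol of 10 gives 11.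

Formylation, step 2. Formylation may also take place at C4 between the two methoxy groups, so that isomeric aldehydes have to be separated, and the activated ring may be formylated twice under forcing conditions.

Fallback for step 2: it sets out from 4 and comes back to the route at 7, so that step 3 is not needed. Bromination with N-bromosuccinimide in MeCN at 0 °C should give 2-bromo-1-heptyl-3,5-dimethoxybenzene F6, substitution para to a methoxy group being the normal course for this mild electrophile. Bromine–lithium exchange with n-BuLi in THF at −78 °C then gives (2-heptyl-4,6-dimethoxyphenyl)lithium F7, which is quenched with CO2 and acidified with aq HCl to give acid 7. Regiocontrol is settled at the stage of a bromide that is easy to purify, and the carboxyl carbon enters in its final oxidation state.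

Kumada coupling, step 1. β-Hydride elimination or chain isomerisation at the alkylnickel stage would lead to reduction of 1 in place of coupling, and homocoupling of either partner would consume material.

Fallback for step 1: it sets out from 1 and comes back to the route at 4. Sonogashira coupling of 1 with hept-1-yne (PdCl2(PPh3)2, CuI, Et3N, 60 °C) would give 1-(hept-1-yn-1-yl)-3,5-dimethoxybenzene F8, and hydrogenation (H2, Pd/C, EtOAc, rt) would saturate the triple bond to give 4. No sp3 carbon–metal species is involved.

## Further compounds

F1 | step 8 | 2,4-dihydroxy-6-pentylbenzoic acid | CCCCCc1cc(O)cc(O)c1C(=O)O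
F2 | step 8 | benzyl 2,4-dihydroxy-6-pentylbenzoate | CCCCCc1cc(O)cc(O)c1C(=O)OCc1ccccc1
F3 | step 8 | benzyl 4-[(2-heptyl-4,6-dimethoxybenzoyl)oxy]-2-hydroxy-6-pentylbenzoate | CCCCCCCc1cc(OC)cc(OC)c1C(=O)Oc1cc(CCCCC)c(C(=O)OCc2ccccc2)c(O)c1
F4 | step 8 | benzyl 4-[(2-heptyl-4,6-dimethoxybenzoyl)oxy]-2-methoxy-6-pentylbenzoate | CCCCCCCc1cc(OC)cc(OC)c1C(=O)Oc1cc(CCCCC)c(C(=O)OCc2ccccc2)c(OC)c1
F5 | step 6 | 2-heptyl-4,6-dimethoxybenzoic trifluoroacetic anhydride | CCCCCCCc1cc(OC)cc(OC)c1C(=O)OC(=O)C(F)(F)F
F6 | step 2 | 2-bromo-1-heptyl-3,5-dimethoxybenzene | CCCCCCCc1cc(OC)cc(OC)c1Br
F7 | step 2 | (2-heptyl-4,6-dimethoxyphenyl)lithium | [Li]c1c(CCCCCCC)cc(OC)cc1OC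
F8 | step 1 | 1-(hept-1-yn-1-yl)-3,5-dimethoxybenzene | CCCCCC#Cc1cc(OC)cc(OC)c1
A1 | alternative 1 | benzyl 4-[(2-heptyl-4,6-dihydroxybenzoyl)oxy]-2-methoxy-6-pentylbenzoate | CCCCCCCc1cc(O)cc(O)c1C(=O)Oc1cc(CCCCC)c(C(=O)OCc2ccccc2)c(OC)c1
A2 | alternative 1 | benzyl 2-methoxy-6-pentyl-4-[(3,5,7-trioxotetradecanoyl)oxy]benzoate | CCCCCCCC(=O)CC(=O)CC(=O)CC(=O)Oc1cc(CCCCC)c(C(=O)OCc2ccccc2)c(OC)c1
A3 | alternative 2 | tert-butyl 4-[(2-heptyl-4,6-dimethoxybenzoyl)oxy]-2-methoxy-6-pentylbenzoate | CCCCCCCc1cc(OC)cc(OC)c1C(=O)Oc1cc(CCCCC)c(C(=O)OC(C)(C)C)c(OC)c1
A4 | alternative 2 | [4-(tert-butoxycarbonyl)-3-methoxy-5-pentylphenyl]boronic acid | CCCCCc1cc(B(O)O)cc(OC)c1C(=O)OC(C)(C)C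
A5 | alternative 3 | benzyl 4-[(2-heptyl-4,6-dimethoxybenzoyl)oxy]-2-methoxy-6-pentylbenzoate | CCCCCCCc1cc(OC)cc(OC)c1C(=O)Oc1cc(CCCCC)c(C(=O)OCc2ccccc2)c(OC)c1
A6 | alternative 3 | 4,4-dimethoxybuta-1,3-dien-2-yl 2-heptyl-4,6-dimethoxybenzoate | C=C(OC(=O)c1c(CCCCCCC)cc(OC)cc1OC)C=C(OC)OC
A7 | alternative 3 | benzyl oct-2-ynoate | CCCCCC#CC(=O)OCc1ccccc1
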